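**Retrosynthetic overview**
1. Target 25 ⇐ macrocyclic alcohol 22 by C6 acylation and C5 desilylation.
2. Key disconnection C6–C7: ring-closing addition of an allylchromium made from a 3-(bromomethyl)butenolide to the C6 aldehyde. The lactone β-carbon C7, normally an acceptor, acts as a donor (d3, homoenolate-type); the step closes the ten-membered carbocycle and sets C6 and C7.
3. Bromobutenolide ⇐ α-methylene lactone from a catalytic asymmetric 2-(ethoxycarbonyl)allylation of the C8 aldehyde (sets C8). Furanone ⇐ gold-catalysed 5-endo cyclisation of an α'-hydroxy ynone.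
4. Hydroxy ynone ⇐ alkyne 6 (C4, C5 from a Sharpless epoxide opened by an alkynylalane) + Weinreb amide 10 (C10 from L-lactic acid by Seebach alkylation).
5. Ring order: lactone (ring C) first, furanone (ring B) second, carbocycle (ring A) last.

Assumption: dioxolanone 7 is bought (otherwise one extra step from L-lactic acid and pivalaldehyde); the ligand enantiomer in steps 8 and 12 is chosen by the face it delivers, confirmed on a model aldehyde.

Atom labels (germacrane numbering): C1 ketone, C2=C3 furanone alkene, O bridge C3–C10, C4 (Me), C5 (OH), C6 (ester), C7/C8 lactone ring fusion, C9 CH2, C10 quaternary (Me), C11=C13 methylene, C12 lactone C=O.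

**Route**

Step 1
Reactants: 1 (E)-but-2-en-1-ol
Product: 2 [(2R,3R)-3-methyloxiran-2-yl]methanol
Conditions: Ti(OiPr)4 (5 mol %), D-(−)-diisopropyl tartrate (6 mol %), t-BuOOH, 4 Å MS, CH2Cl2, −20 °C
Reagents that add atoms: tert-butyl hydroperoxide, CC(C)(C)OO
Why: Sharpless asymmetric epoxidation of an E-allylic alcohol; the D-tartrate catalyst gives the (2R,3R)-trans-epoxide, which fixes the future C5 oxygen and, after inversion in step 2, C4.

Step 2
Reactants: 2 [(2R,3R)-3-methyloxiran-2-yl]methanol; 3 ethynyltrimethylsilane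
Product: 5 (2S,3R)-3-methylpent-4-yne-1,2-diol, via silylalkyne diol 4 (not isolated)
Conditions: 3, n-BuLi, toluene, 0 °C; Et2AlCl; add 2, 0 °C to rt; then MeOH, K2CO3, rt
Reagents that add atoms: none
Why: Alkynylalane opening of a 2,3-epoxy alcohol, in which the aluminium alkoxide delivers the alkynyl group to C3 with SN2 inversion (anti opening of the trans-epoxide gives C4-Me/C5-OH syn), followed by carbonate methanolysis of the alkynyl C–Si bond.

Step 3
Reactants: 5 (2S,3R)-3-methylpent-4-yne-1,2-diol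
Product: 6 (3R,4S)-3-methyl-4,5-bis(triethylsilyloxy)pent-1-yne
Conditions: Et3SiCl (2.3 equiv), imidazole, DMF, 0 °C to rt
Reagents that add atoms: chlorotriethylsilane, CC[Si](Cl)(CC)CC
Why: Imidazole-promoted silylation of both hydroxyls; the primary ether is the latent C6 aldehyde and the secondary ether protects C5-OH.

Step 4
Reactants: 7 (2S,5S)-2-tert-butyl-5-methyl-1,3-dioxolan-4-one; 8 allyl bromide
Product: 9 (2S,5R)-2-tert-butyl-5-methyl-5-(prop-2-en-1-yl)-1,3-dioxolan-4-one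
Conditions: LDA, THF, −78 °C; 8, −78 to −30 °C
Reagents that add atoms: none
Why: Seebach self-regeneration of stereocentres: the planar enolate is allylated anti to the tert-butyl group, so allyl replaces H with retention and sets the C10 quaternary centre (R).

Step 5
Reactants: 9 (2S,5R)-2-tert-butyl-5-methyl-5-(prop-2-en-1-yl)-1,3-dioxolan-4-one
Product: 10 (2R)-2-hydroxy-N-methoxy-N,2-dimethylpent-4-enamide
Conditions: MeNH(OMe)·HCl, i-PrMgCl, THF, −20 to 0 °C; aq. NH4Cl
Reagents that add atoms: N,O-dimethylhydroxylamine hydrochloride, CNOC.Cl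
Why: Weinreb aminolysis of the acylal lactone by the magnesium amide, with loss of the pivalaldehyde auxiliary and no change at C10.

Step 6
Reactants: 6 (3R,4S)-3-methyl-4,5-bis(triethylsilyloxy)pent-1-yne; 10 (2R)-2-hydroxy-N-methoxy-N,2-dimethylpent-4-enamide
Product: 11 (4R,8R,9S)-4-hydroxy-4,8-dimethyl-9,10-bis(triethylsilyloxy)dec-1-en-6-yn-5-one
Conditions: 6, n-BuLi, THF, −78 °C; add to 10 pre-treated with n-BuLi (1 equiv), THF, −78 to −20 °C; aq. NH4Cl
Reagents that add atoms: none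
Why: Weinreb ketone synthesis: the lithium acetylide adds only once because the N-methoxy chelate survives until work-up, giving the α'-hydroxy ynone.

Step 7
Reactants: 11 (4R,8R,9S)-4-hydroxy-4,8-dimethyl-9,10-bis(triethylsilyloxy)dec-1-en-6-yn-5-one
Product: 13 (3R,7R,8S)-3-hydroxy-3,7-dimethyl-4-oxo-8,9-bis(triethylsilyloxy)non-5-ynal, via ozonide 12 (not isolated)
Conditions: O3, CH2Cl2, −78 °C (Sudan Red 7B end point); PPh3, −78 °C to rt
Reagents that add atoms: ozone, [O-][O+]=O
Why: Ozonolysis with reductive work-up; ozone cleaves the terminal alkene far faster than the electron-poor conjugated alkyne and unmasks the C8 aldehyde.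

Step 8
Reactants: 13 (3R,7R,8S)-3-hydroxy-3,7-dimethyl-4-oxo-8,9-bis(triethylsilyloxy)non-5-ynal; 14 ethyl 2-(bromomethyl)acrylate
Product: 16 (5R)-5-[(2R,6R,7S)-2-hydroxy-2,6-dimethyl-3-oxo-7,8-bis(triethylsilyloxy)oct-4-yn-1-yl]-3-methylideneoxolan-2-one, via hydroxy ester 15 (not isolated)
Conditions: CrCl2 (10 mol %), 1,8-bis(4-isopropyl-4,5-dihydrooxazol-2-yl)-3,6-diphenylcarbazole (enantiomer giving Re-face addition, 12 mol %), Mn, Cp2ZrCl2, THF, rt; then PPTS, CH2Cl2, rt
Reagents that add atoms: none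
Why: Chromium-catalysed asymmetric Nozaki–Hiyama-type 2-(alkoxycarbonyl)allylation (the allyl bromide becomes a nucleophile by reduction) with ligand-controlled Re-face addition that sets C8, followed by acid-catalysed lactonisation of the γ-hydroxy ester.

Step 9
Reactants: 16 (5R)-5-[(2R,6R,7S)-2-hydroxy-2,6-dimethyl-3-oxo-7,8-bis(triethylsilyloxy)oct-4-yn-1-yl]-3-methylideneoxolan-2-one
Product: 18 (5S)-3-(bromomethyl)-5-[(2R,6R,7S)-2-hydroxy-2,6-dimethyl-3-oxo-7,8-bis(triethylsilyloxy)oct-4-yn-1-yl]furan-2(5H)-one, via dibromide 17 (not isolated)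
Conditions: Br2 (1.0 equiv), CH2Cl2, −20 °C, dark; then Et3N, −20 to 0 °C
Reagents that add atoms: bromine, BrBr
Why: Electrophilic bromine addition to the exocyclic alkene (much faster than to the conjugated alkyne), then E2 dehydrobromination into the ring, the same bromination–elimination that converts itaconates into (bromomethyl)fumarates, leaving C8 untouched.

Step 10
Reactants: 18 (5S)-3-(bromomethyl)-5-[(2R,6R,7S)-2-hydroxy-2,6-dimethyl-3-oxo-7,8-bis(triethylsilyloxy)oct-4-yn-1-yl]furan-2(5H)-one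
Product: 19 (5S)-5-{[(2R)-5-[(2S,3S)-3,4-bis(triethylsilyloxy)butan-2-yl]-2-methyl-3-oxo-2,3-dihydrofuran-2-yl]methyl}-3-(bromomethyl)furan-2(5H)-one
Conditions: (Ph3P)AuNTf2 (5 mol %), toluene, rt
Reagents that add atoms: none
Why: π-Acid (monovalent gold) activation of the ynone triggers 5-endo-dig attack of the tertiary hydroxyl and protodeauration, a cycloisomerisation to the 3(2H)-furanone that leaves C10 unchanged.

Step 11
Reactants: 19 (5S)-5-{[(2R)-5-[(2S,3S)-3,4-bis(triethylsilyloxy)butan-2-yl]-2-methyl-3-oxo-2,3-dihydrofuran-2-yl]methyl}-3-(bromomethyl)furan-2(5H)-one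
Product: 20 (2S,3S)-3-[(5R)-5-{[(2S)-4-(bromomethyl)-5-oxo-2,5-dihydrofuran-2-yl]methyl}-5-methyl-4-oxo-4,5-dihydrofuran-2-yl]-2-(triethylsilyloxy)butanal
Conditions: (COCl)2, DMSO, CH2Cl2, −78 to −40 °C; i-Pr2NEt, −78 to −20 °C
Reagents that add atoms: none
Why: Swern oxidation applied directly to the silyl ether: the activated sulfoxide cleaves only the unhindered primary triethylsilyl ether and oxidises it to the aldehyde, leaving the secondary ether and C5 untouched at low temperature.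

Step 12
Reactants: 20 (2S,3S)-3-[(5R)-5-{[(2S)-4-(bromomethyl)-5-oxo-2,5-dihydrofuran-2-yl]methyl}-5-methyl-4-oxo-4,5-dihydrofuran-2-yl]-2-(triethylsilyloxy)butanal
Product: 22 (4S,5S,6S,7S,8S,10R)-6-hydroxy-1-oxo-5-(triethylsilyloxy)-3,10-epoxygermacra-2,11(13)-dien-12,8-olide, via allylchromium species 21 (not isolated)
Conditions: CrCl2 (4 equiv), 1,8-bis(4-isopropyl-4,5-dihydrooxazol-2-yl)-3,6-diphenylcarbazole (enantiomer giving Si-face addition, 4.4 equiv), i-Pr2NEt, THF, syringe-pump addition of 20 to 2 mM, rt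
Reagents that add atoms: none
Why: Proposed new method: two-electron reduction of the allylic C–Br bond by divalent chromium turns butenolide C7, normally the acceptor β-carbon of the unsaturated lactone, into a donor (allylchromium 21, a d3 homoenolate-type species) that adds to the C6 aldehyde through a closed Zimmerman–Traxler chair in which the ring-locked E-allyl geometry enforces the anti (6S,7S) relationship, bond formation anti to the C8–C9 bond gives the trans-lactone and the ligand steers attack to the Si face of C6, the closest known reactions being chromium- or zinc-mediated allylations of aldehydes with 3-(bromomethyl)furan-2(5H)-ones and Nozaki–Hiyama–Kishi macrocyclisations to ten-membered germacranolides.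

Step 13
Reactants: 22 (4S,5S,6S,7S,8S,10R)-6-hydroxy-1-oxo-5-(triethylsilyloxy)-3,10-epoxygermacra-2,11(13)-dien-12,8-olide; 23 isobutyric anhydride
Product: 24 (4S,5S,6S,7R,8S,10R)-6-(2-methylpropanoyloxy)-1-oxo-5-(triethylsilyloxy)-3,10-epoxygermacra-2,11(13)-dien-12,8-olide
Conditions: DMAP (0.2 equiv), Et3N, CH2Cl2, 0 °C to rt
Reagents that add atoms: none
Why: DMAP-catalysed acylation of the only free hydroxyl (C6), with retention.

Step 14
Reactants: 24 (4S,5S,6S,7R,8S,10R)-6-(2-methylpropanoyloxy)-1-oxo-5-(triethylsilyloxy)-3,10-epoxygermacra-2,11(13)-dien-12,8-olide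
Product: 25 (4S,5S,6S,7R,8S,10R)-5-hydroxy-6-(2-methylpropanoyloxy)-1-oxo-3,10-epoxygermacra-2,11(13)-dien-12,8-olide (CNP0141385.1)
Conditions: HF·pyridine, pyridine, THF, 0 °C to rt
Reagents that add atoms: none
Why: Acidic fluoride desilylation cleaves the Si–O bond without base, so neither acyl migration from O6 to O5 nor conjugate addition to the methylene lactone occurs.

**Compound list**
1 | (E)-but-2-en-1-ol | C/C=C/CO | starting material
2 | [(2R,3R)-3-methyloxiran-2-yl]methanol | OC[C@H]1O[C@@H]1C | intermediate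
3 | ethynyltrimethylsilane | C#C[Si](C)(C)C | starting material
4 | (2S,3R)-3-methyl-5-(trimethylsilyl)pent-4-yne-1,2-diol (in the flask as its aluminium alkoxide) | C[Si](C)(C)C#C[C@@H](C)[C@H](O)CO | intermediate
5 | (2S,3R)-3-methylpent-4-yne-1,2-diol | C#C[C@@H](C)[C@H](O)CO | intermediate
6 | (3R,4S)-3-methyl-4,5-bis(triethylsilyloxy)pent-1-yne | C#C[C@@H](C)[C@H](O[Si](CC)(CC)CC)CO[Si](CC)(CC)CC | intermediate
7 | (2S,5S)-2-tert-butyl-5-methyl-1,3-dioxolan-4-one | C[C@@H]1O[C@H](C(C)(C)C)OC1=O | starting material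
8 | allyl bromide | C=CCBr | starting material
9 | (2S,5R)-2-tert-butyl-5-methyl-5-(prop-2-en-1-yl)-1,3-dioxolan-4-one | C[C@]1(CC=C)O[C@H](C(C)(C)C)OC1=O | intermediate
10 | (2R)-2-hydroxy-N-methoxy-N,2-dimethylpent-4-enamide | C=CC[C@@](C)(O)C(=O)N(C)OC | intermediate
11 | (4R,8R,9S)-4-hydroxy-4,8-dimethyl-9,10-bis(triethylsilyloxy)dec-1-en-6-yn-5-one | C=CC[C@@](C)(O)C(=O)C#C[C@@H](C)[C@H](O[Si](CC)(CC)CC)CO[Si](CC)(CC)CC | intermediate
12 | 1,2,4-trioxolane (ozonide) of the terminal alkene of 11, mixture at the ozonide carbon | C1OC(OO1)C[C@@](C)(O)C(=O)C#C[C@@H](C)[C@H](O[Si](CC)(CC)CC)CO[Si](CC)(CC)CC | intermediate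
13 | (3R,7R,8S)-3-hydroxy-3,7-dimethyl-4-oxo-8,9-bis(triethylsilyloxy)non-5-ynal | O=CC[C@@](C)(O)C(=O)C#C[C@@H](C)[C@H](O[Si](CC)(CC)CC)CO[Si](CC)(CC)CC | intermediate
14 | ethyl 2-(bromomethyl)acrylate | C=C(CBr)C(=O)OCC | starting material
15 | ethyl (4R,6R,10R,11S)-4,6-dihydroxy-6,10-dimethyl-2-methylidene-7-oxo-11,12-bis(triethylsilyloxy)dodec-8-ynoate | C=C(C[C@@H](O)C[C@@](C)(O)C(=O)C#C[C@@H](C)[C@H](O[Si](CC)(CC)CC)CO[Si](CC)(CC)CC)C(=O)OCC | intermediate
16 | (5R)-5-[(2R,6R,7S)-2-hydroxy-2,6-dimethyl-3-oxo-7,8-bis(triethylsilyloxy)oct-4-yn-1-yl]-3-methylideneoxolan-2-one | C=C1C[C@@H](OC1=O)C[C@@](C)(O)C(=O)C#C[C@@H](C)[C@H](O[Si](CC)(CC)CC)CO[Si](CC)(CC)CC | intermediate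
17 | 3-bromo-3-(bromomethyl) derivative of lactone 16 (both C3 epimers) | BrCC1(Br)C[C@@H](OC1=O)C[C@@](C)(O)C(=O)C#C[C@@H](C)[C@H](O[Si](CC)(CC)CC)CO[Si](CC)(CC)CC | intermediate
18 | (5S)-3-(bromomethyl)-5-[(2R,6R,7S)-2-hydroxy-2,6-dimethyl-3-oxo-7,8-bis(triethylsilyloxy)oct-4-yn-1-yl]furan-2(5H)-one | BrCC1=C[C@@H](OC1=O)C[C@@](C)(O)C(=O)C#C[C@@H](C)[C@H](O[Si](CC)(CC)CC)CO[Si](CC)(CC)CC | intermediate
19 | (5S)-5-{[(2R)-5-[(2S,3S)-3,4-bis(triethylsilyloxy)butan-2-yl]-2-methyl-3-oxo-2,3-dihydrofuran-2-yl]methyl}-3-(bromomethyl)furan-2(5H)-one | BrCC1=C[C@@H](OC1=O)C[C@@]2(C)OC(=CC2=O)[C@@H](C)[C@H](O[Si](CC)(CC)CC)CO[Si](CC)(CC)CC | intermediate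
20 | (2S,3S)-3-[(5R)-5-{[(2S)-4-(bromomethyl)-5-oxo-2,5-dihydrofuran-2-yl]methyl}-5-methyl-4-oxo-4,5-dihydrofuran-2-yl]-2-(triethylsilyloxy)butanal | BrCC1=C[C@@H](OC1=O)C[C@@]2(C)OC(=CC2=O)[C@@H](C)[C@H](O[Si](CC)(CC)CC)C=O | intermediate
21 | allylchromium dichloride formed from 20 at C13 (ancillary ligand not drawn) | Cl[Cr](Cl)CC1=C[C@@H](OC1=O)C[C@@]2(C)OC(=CC2=O)[C@@H](C)[C@H](O[Si](CC)(CC)CC)C=O | intermediate
22 | (4S,5S,6S,7S,8S,10R)-6-hydroxy-1-oxo-5-(triethylsilyloxy)-3,10-epoxygermacra-2,11(13)-dien-12,8-olide | C=C1C(=O)O[C@H]2C[C@@]3(C)OC(=CC3=O)[C@@H](C)[C@H](O[Si](CC)(CC)CC)[C@@H](O)[C@H]12 | intermediate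
23 | isobutyric anhydride | CC(C)C(=O)OC(=O)C(C)C | starting material
24 | (4S,5S,6S,7R,8S,10R)-6-(2-methylpropanoyloxy)-1-oxo-5-(triethylsilyloxy)-3,10-epoxygermacra-2,11(13)-dien-12,8-olide | C=C1C(=O)O[C@H]2C[C@@]3(C)OC(=CC3=O)[C@@H](C)[C@H](O[Si](CC)(CC)CC)[C@@H](OC(=O)C(C)C)[C@H]12 | intermediate
25 | (4S,5S,6S,7R,8S,10R)-5-hydroxy-6-(2-methylpropanoyloxy)-1-oxo-3,10-epoxygermacra-2,11(13)-dien-12,8-olide | C=C1C(=O)O[C@H]2C[C@@]3(C)OC(=CC3=O)[C@@H](C)[C@H](O)[C@@H](OC(=O)C(C)C)[C@H]12 | target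

**Step count and risks**

Total steps: 14. Longest linear sequence: 12 (steps 1–3 and 6–14, from 1 to 25).

Most likely to fail:

1. Step 12 (ring closure). The chair transition state pairs 6S with the trans-lactone, but the C5 silyloxy group on its own favours the opposite (Felkin, 6R) face of the aldehyde, and oligomerisation competes. The fallback closes the carbocycle before the furanone. It sets out from 18: selective Swern oxidation of the primary silyl ether gives ynone aldehyde F1. CrCl2-mediated ring closure under high dilution then gives the flexible ten-membered hydroxy ynone F2, which has no bridging furanone to constrain the approach. (Ph3P)AuNTf2 finally closes the furanone across the ring, and the route is rejoined at 22.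

2. Step 9 (bromination–elimination). Bromine may be captured by the hydroxy ynone (bromocyclisation to a bromofuranone), or the dibromide may eliminate to the exocyclic vinyl bromide. The fallback avoids electrophilic bromine and sets out from 11. (Ph3P)AuNTf2 gives allyl furanone F3, and OsO4 (cat.)/NaIO4/2,6-lutidine gives aldehyde F4. Catalytic asymmetric NiCl2/CrCl2 vinylation with vinyl iodide and a chiral sulfonamide ligand gives the 8S allylic alcohol F5. Acylation with 2-(bromomethyl)acryloyl chloride and 2,6-lutidine gives diene ester F6. Ring-closing metathesis with the second-generation Hoveyda–Grubbs catalyst (toluene, 80 °C) forms the bromobutenolide, and the route is rejoined at 19.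

3. Step 8 (asymmetric allylation). The free β-hydroxyl and the ynone may bind to, or be reduced by, low-valent chromium, which would erode turnover and C8 selectivity. The fallback uses no reducing metal and sets out from 13 and 14. Bromide 14 is borylated (B2pin2, CuCl, LiCl, KOAc, DMF) to allylboronate F7. F7 adds to 13 under chiral phosphoric acid catalysis (TRIP, toluene, −30 °C) through a closed boron chair to give hydroxy ester 15; this catalysed variant with an ester-bearing allylboronate is an extrapolation from simple allylboronates. PPTS then gives lactone 16, where the route is rejoined.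

Further compounds
F1 | step 12 | (2S,3R,7R)-8-[(2S)-4-(bromomethyl)-5-oxo-2,5-dihydrofuran-2-yl]-7-hydroxy-3,7-dimethyl-6-oxo-2-(triethylsilyloxy)oct-4-ynal | BrCC1=C[C@@H](OC1=O)C[C@@](C)(O)C(=O)C#C[C@@H](C)[C@H](O[Si](CC)(CC)CC)C=O
F2 | step 12 | (4R,5S,6S,7S,8S,10R)-6,10-dihydroxy-1-oxo-5-(triethylsilyloxy)germacr-11(13)-en-2-yn-12,8-olide | C=C1C(=O)O[C@H]2C[C@@](C)(O)C(=O)C#C[C@@H](C)[C@H](O[Si](CC)(CC)CC)[C@@H](O)[C@H]12
F3 | step 9 | (2R)-5-[(2S,3S)-3,4-bis(triethylsilyloxy)butan-2-yl]-2-methyl-2-(prop-2-en-1-yl)furan-3(2H)-one | C=CC[C@@]1(C)OC(=CC1=O)[C@@H](C)[C@H](O[Si](CC)(CC)CC)CO[Si](CC)(CC)CC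
F4 | step 9 | 2-[(2R)-5-[(2S,3S)-3,4-bis(triethylsilyloxy)butan-2-yl]-2-methyl-3-oxo-2,3-dihydrofuran-2-yl]acetaldehyde | O=CC[C@@]1(C)OC(=CC1=O)[C@@H](C)[C@H](O[Si](CC)(CC)CC)CO[Si](CC)(CC)CC
F5 | step 9 | (2R)-5-[(2S,3S)-3,4-bis(triethylsilyloxy)butan-2-yl]-2-[(2S)-2-hydroxybut-3-en-1-yl]-2-methylfuran-3(2H)-one | C=C[C@@H](O)C[C@@]1(C)OC(=CC1=O)[C@@H](C)[C@H](O[Si](CC)(CC)CC)CO[Si](CC)(CC)CC
F6 | step 9 | (2S)-1-[(2R)-5-[(2S,3S)-3,4-bis(triethylsilyloxy)butan-2-yl]-2-methyl-3-oxo-2,3-dihydrofuran-2-yl]but-3-en-2-yl 2-(bromomethyl)prop-2-enoate | C=C(CBr)C(=O)O[C@H](C=C)C[C@@]1(C)OC(=CC1=O)[C@@H](C)[C@H](O[Si](CC)(CC)CC)CO[Si](CC)(CC)CC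
F7 | step 8 | ethyl 2-[(4,4,5,5-tetramethyl-1,3,2-dioxaborolan-2-yl)methyl]prop-2-enoate | C=C(CB1OC(C)(C)C(C)(C)O1)C(=O)OCC
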